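**Plan**
1. Retrosynthetic cuts: C6–Cl with C5=C16 (ene chlorination of a C5-methyl alkene), C20–Cl (opening of an 11,20-epoxide), C2–C3 (pinacol), C9–C10 (aldol), O–C19 (lactone), C4–H (ketal reduction), O–C4 (pyran from a furan), C8–C17 (crotylation).
2. Enabling feature: the pyran O/C4/C5/C6/C7/C8 carries C16 on C5, oxygen on C7 and carbon on C4 and C8. It is therefore an oxidised 2,3,5-trisubstituted furan: its four ring carbons are C4–C7, and the neighbouring tertiary carbinol C8 supplies the ring oxygen.
3. Forward order: furan → pyranone (step 8) → γ-lactone (step 14). Ring A is made separately by a Diels–Alder reaction and joined at C9–C10 (step 21). The eight-membered oxocane ring, which completes the ten-membered carbocycle, closes at C2–C3 (step 27).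
4. Absolute stereochemistry comes from a catalytic asymmetric crotylboration (C8/C17) and a catalytic asymmetric Diels–Alder reaction (C1/C14). Everything else is relayed from these centres.
5. C4 is set by invertive opening of a ketal tethered through O9, and C7 by hydride attack anti to the C17 branch. C9/C10 come from an open aldol transition state on the enol-ether face anti to O14, and C2/C3 from the pinacol step.
6. C11 is set by epoxidation anti to C15, and C6 by chlorination on the pyran face not covered by the carbon bridge.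

Key step: step 8

Numbering:
- C1 is the quaternary ring-A carbon bearing C15H3; C2 and C3 are the acetoxy methines leading to C4.
- C4 and C8 are the carbons of the ether bridge. C5 carries C16, C6 carries Cl, and C7 is the lactone O–CH.
- C9 is the acetoxy methine on C8 and C10 is the ring-fusion CH.
- C11 is the carbinol carbon carrying C20; C12–C14 complete ring A, with C14 acetoxylated.
- C17, C18 and C19 are the lactone CH, its methyl and the carbonyl. O8 is the pyran oxygen.

Assumption: the antipodes named for the two chiral catalysts (steps 7 and 16) are those expected from the accepted transition-state models. If the sense of induction is the reverse, the mirror-image catalyst is used.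

Step 1
Reactants: 1 methyl 3-methylfuran-2-carboxylate
Product: 2 (3-methylfuran-2-yl)methanol
Conditions: LiAlH4, Et2O, 0 °C
Reagents that add atoms: none
Why: Ester reduction with a complex hydride; the furan is inert and the new carbinol carbon is C3.

Step 2
Reactants: 2 (3-methylfuran-2-yl)methanol
Product: 3 tert-butyldimethyl[(3-methylfuran-2-yl)methoxy]silane
Conditions: TBSCl, imidazole, DMF, rt
Reagents that add atoms: tert-butyldimethylsilyl chloride, CC(C)(C)[Si](C)(C)Cl
Why: Silyl ether formation; the primary TBS ether withstands lithiation, singlet oxygen and the low-temperature Lewis acids used up to step 24.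

Step 3
Reactants: 4 methyl glycolate
Product: 5 methyl 2-(triethylsilyloxy)acetate
Conditions: TESCl, imidazole, CH2Cl2, 0 °C
Reagents that add atoms: chlorotriethylsilane, CC[Si](Cl)(CC)CC
Why: Silyl ether formation; TES is chosen because mild acid removes it later while the TBS ether on C3 stays.

Step 4
Reactants: 5 methyl 2-(triethylsilyloxy)acetate
Product: 6 N-methoxy-N-methyl-2-(triethylsilyloxy)acetamide
Conditions: MeNH(OMe)·HCl, iPrMgCl, THF, −20 °C
Reagents that add atoms: N,O-dimethylhydroxylamine hydrochloride, CNOC.Cl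
Why: Weinreb amide synthesis from an ester with the magnesium amide; the amide stops the coming acylation at the ketone stage.

Step 5
Reactants: 3 tert-butyldimethyl[(3-methylfuran-2-yl)methoxy]silane; 6 N-methoxy-N-methyl-2-(triethylsilyloxy)acetamide
Product: 8 1-[5-(tert-butyldimethylsilyloxymethyl)-4-methylfuran-2-yl]-2-(triethylsilyloxy)ethan-1-one, via 5-lithiofuran 7 (not isolated)
Conditions: nBuLi, THF, −78 → 0 °C; 6, −78 °C
Reagents that add atoms: none
Why: Alpha-lithiation of the furan at its only free alpha position (C7) followed by Weinreb ketone synthesis; the chelated tetrahedral adduct prevents a second addition.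

Step 6
Reactants: 9 (E)-but-2-ene
Product: 11 diisopropyl (E)-but-2-en-1-ylboronate, via E-crotylpotassium 10 (not isolated)
Conditions: nBuLi, KOtBu, THF, −50 °C; B(OiPr)3, −78 °C; HCl in Et2O
Reagents that add atoms: triisopropyl borate, CC(C)OB(OC(C)C)OC(C)C
Why: Allylic metalation with the nBuLi/KOtBu superbase and borylation; at this temperature the crotyl anion keeps its E geometry, which the boronate inherits.

Step 7
Reactants: 8 furyl ketone; 11 diisopropyl (E)-but-2-en-1-ylboronate
Product: 12 (2R,3S)-2-[5-(tert-butyldimethylsilyloxymethyl)-4-methylfuran-2-yl]-3-methyl-1-(triethylsilyloxy)pent-4-en-2-ol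
Conditions: (S)-3,3′-dibromo-1,1′-bi-2-naphthol (15 mol %), PhCF3–toluene, −35 °C
Reagents that add atoms: none
Why: Chiral-diol-catalysed asymmetric crotylboration of a ketone through a closed chair: the flat furyl group sits equatorial, so the E-boronate gives OH and CH3 anti along C7–C8–C17–C19 as in the target, and the catalyst-bound boronate attacks the Si face of the ketone, which fixes C8 and C17 absolutely; the vinyl group is the masked C19 carboxyl.

Step 8
Reactants: 12 furyl carbinol (2R,3S)
Product: 15 pyranone hemiketal (6-hydroxy-2H-pyran-3(6H)-one; C4–OH on the face of C9; C7 ketone; C5-methyl enone), via furan endoperoxide 13 (not isolated), via Z-enedione 14 (not isolated)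
Conditions: O2, 5,10,15,20-tetraphenylporphyrin (0.5 mol %), white LED, CH2Cl2, −78 °C; Me2S, −78 °C → rt
Reagents that add atoms: dioxygen, O=O
Why: The excited porphyrin passes its energy to O2, and the singlet oxygen so formed cycloadds (4+2) across the furan alpha carbons C4 and C7 to give the 2,3,7-trioxabicyclo[2.2.1]heptene 13. Me2S removes one peroxide oxygen and the bicycle unravels to the Z-enedione 14, which has carbonyl groups at C4 and C7. The C8 hydroxyl then adds to the C4 carbonyl in a 6-exo-trig closure that makes the O–C4 bond and the pyran ring, and the hemiketal is the resting state. This is the photooxidative form of the Achmatowicz rearrangement of furyl carbinols. The only new stereocentre is anomeric C4: it equilibrates through 14, is expected to settle with OH axial (anomeric effect) and the CH2OTBS arm equatorial, and needs no control because both anomers converge in step 9. The step needs the furan to react in preference to the C19 vinyl group, which is secured because an alkylated furan traps singlet oxygen far faster than a monosubstituted alkene can undergo an ene reaction; the neutral cold medium leaves C8, C17 and both silyl ethers untouched.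

Step 9
Reactants: 15 pyranone hemiketal
Product: 17 6,8-dioxabicyclo[3.2.1]oct-3-en-2-one (O9 bonded to C4; CH2OTBS on C4; but-3-en-2-yl on C8), via C9-hydroxy hemiketal 16 (not isolated)
Conditions: PPTS, MeOH, 0 °C; then CSA (5 mol %), 4 Å MS, CH2Cl2, rt
Reagents that add atoms: none
Why: Selective acid cleavage of the TES ether followed by bicycloketalisation of an Achmatowicz product with its pendant hydroxyl; the short C8–C9–O9 tether can reach C4 only on the face that carries C9, so C4 is fixed with O9 above and C3 below.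

Step 10
Reactants: 17 bicyclic enone ketal
Product: 18 (C3/C9-cis) 2H-pyran-3(6H)-one with C4–H, free C9 carbinol, CH2OTBS on C4 and but-3-en-2-yl on C8
Conditions: Et3SiH, TiCl4, CH2Cl2, −78 °C
Reagents that add atoms: none
Why: Invertive reductive cleavage of a bicyclic ketal with Et3SiH/TiCl4: titanium binds the less hindered O9, the C4–O9 bond lengthens while the tethered alkoxide still covers the upper face, and the silane delivers hydride axially from below, so C3 ends cis to C9 as the later bridge requires, whereas direct reduction of 15 would be steered to the wrong face by the larger C17 branch.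

Step 11
Reactants: 18 C9 alcohol
Product: 19 C9 triethylsilyl ether of 18
Conditions: TESCl, imidazole, CH2Cl2, 0 °C
Reagents that add atoms: chlorotriethylsilane, CC[Si](Cl)(CC)CC
Why: Silylation keeps O9 from capturing the C19 carbonyl as a five-membered lactol or spirolactone in the next steps.

Step 12
Reactants: 19 enone with C17 vinyl branch
Product: 21 C19 aldehyde (C7 enone intact), via secondary ozonide 20 (not isolated)
Conditions: O3, CH2Cl2, −78 °C, Sudan Red 7B endpoint; Me2S, −78 °C → rt
Reagents that add atoms: ozone, [O-][O+]=O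
Why: Ozonolysis; the electron-poor trisubstituted enone alkene reacts much more slowly than the terminal vinyl group, and the neutral reductive work-up spares C17.

Step 13
Reactants: 21 keto aldehyde
Product: 22 C7,C19-diol (C7–OH cis to the C17 branch)
Conditions: NaBH4, CeCl3·7H2O, MeOH, −78 → −20 °C
Reagents that add atoms: none
Why: Luche reduction (1,2-selective): with the cis C3 and C9 arms pseudoequatorial the C17 branch is pseudoaxial next to the carbonyl, so hydride enters axially from the opposite (upper) face and places O7 on the same side as C17; the aldehyde is reduced as well.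

Step 14
Reactants: 22 diol
Product: 24 cis-fused γ-lactone (C19(=O)–O7; CH2OTES on C8; CH2OTBS on C4; C5=C6), via lactol 23 (not isolated)
Conditions: TEMPO (20 mol %), PhI(OAc)2, CH2Cl2, rt
Reagents that add atoms: none
Why: Oxidative lactonisation of a 1,4-diol with TEMPO/PhI(OAc)2: the hindered oxoammonium ion takes the primary C19 carbinol first, the aldehyde is trapped by the cis C7 hydroxyl, and the lactol is oxidised on, all under conditions too mild to epimerise C17.

Step 15
Reactants: 24 lactone
Product: 25 C9 aldehyde of the pyran lactone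
Conditions: (COCl)2, DMSO, CH2Cl2, −78 → −35 °C; Et3N, −78 °C → rt
Reagents that add atoms: none
Why: Swern oxidation applied directly to a primary TES ether (cleavage by the activated sulfonium reagent, then oxidation), a known chemoselective process that leaves primary TBS ethers alone; the aldehyde has no alpha hydrogen.

Step 16
Reactants: 26 methacrolein; 27 (E)-1-(trimethylsilyloxy)buta-1,3-diene
Product: 28 (1R,2S)-1-methyl-2-(trimethylsilyloxy)cyclohex-3-ene-1-carbaldehyde
Conditions: (R)-3,3-diphenyl-1-(o-tolyl)tetrahydro-1H,3H-pyrrolo[1,2-c][1,3,2]oxazaborole (10 mol %), Tf2NH (8 mol %), CH2Cl2, −78 °C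
Reagents that add atoms: none
Why: Enantioselective Diels–Alder reaction catalysed by a protonated chiral oxazaborolidine: the 1-silyloxy group directs "ortho" bonding (C14–C1), the formyl group lies endo so that O14 and C2 end cis, and the bound s-trans enal is open on one face only, which sets quaternary C1 and C14.

Step 17
Reactants: 28 Diels–Alder aldehyde
Product: 30 (1S,6S)-6-(hydroxymethyl)-6-methylcyclohex-2-en-1-ol, via TMS ether alcohol 29 (not isolated)
Conditions: NaBH4, MeOH, 0 °C; aq. citric acid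
Reagents that add atoms: none
Why: Borohydride reduction of the non-enolisable aldehyde followed by acid cleavage of the labile TMS ether gives the diol for uniform protection.

Step 18
Reactants: 30 diol
Product: 31 bis(tert-butyldimethylsilyl) ether of 30
Conditions: TBSOTf, 2,6-lutidine, CH2Cl2, 0 °C
Reagents that add atoms: tert-butyldimethylsilyl triflate, CC(C)(C)[Si](C)(C)OS(=O)(=O)C(F)(F)F
Why: Silylation with the triflate, which is reactive enough for both neopentyl-type hydroxyls.

Step 19
Reactants: 31 bis-silyl ether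
Product: 32 (4S,5S)-4-(tert-butyldimethylsilyloxy)-5-(tert-butyldimethylsilyloxymethyl)-5-methylcyclohex-2-en-1-one
Conditions: Rh2(cap)4 (1 mol %), tBuOOH, K2CO3, CH2Cl2, rt
Reagents that add atoms: tert-butyl hydroperoxide, CC(C)(C)OO
Why: Catalytic allylic C–H oxidation: the peroxyl radical abstracts hydrogen from the free methylene C11 rather than from C14–H, which is buried beside the quaternary carbon, and oxygen ends at the less hindered allyl terminus to give the C11 enone.

Step 20
Reactants: 32 enone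
Product: 34 cross-conjugated trimethylsilyl dienol ether (C10=C11(OTMS)–C12=C13), via lithium dienolate 33 (not isolated)
Conditions: LDA, THF, −78 °C; TMSCl
Reagents that add atoms: chlorotrimethylsilane, C[Si](C)(C)Cl
Why: Kinetic alpha-prime deprotonation of a cyclohexenone and O-silylation give a regiodefined C10 nucleophile next to the quaternary carbon.

Step 21
Reactants: 25 C9 aldehyde; 34 silyl dienol ether
Product: 35 C9–C10 aldol (9-OH; C11 enone; 9,10-syn; C9 trans to C2 on ring A)
Conditions: BF3·OEt2, CH2Cl2, −78 °C; aq. NaHCO3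
Reagents that add atoms: none
Why: Mukaiyama aldol addition through an open transition state: the aldehyde meets the dienol ether on the face that carries only C15 (anti to O14 and to the C2 arm), which sets C10, and the antiperiplanar array with fully substituted C8 anti to quaternary C1 and the C=O dipole opposed to the enol C–O bond gives the 9,10-syn relationship of the target, which a closed transition state of a cyclic enolate would not give.

Step 22
Reactants: 35 aldol enone
Product: 36 saturated C11 ketone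
Conditions: [(Ph3P)CuH]6, toluene, H2O (2 equiv), rt
Reagents that add atoms: none
Why: Conjugate reduction with copper hydride (Stryker reagent), selective for the enone over the trisubstituted C5=C6 alkene, the lactone and the free carbinol.

Step 23
Reactants: 36 β-hydroxy ketone
Product: 37 C11=C20 exocyclic alkene
Conditions: Zn, CH2Br2, TiCl4 (preformed in THF), CH2Cl2, 0 °C → rt
Reagents that add atoms: dibromomethane, BrCBr
Why: Lombardo methylenation; the non-basic gem-dimetallic reagent converts an enolisable β-hydroxy ketone without retro-aldol cleavage or C10 epimerisation and ignores the lactone.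

Step 24
Reactants: 37 C9 alcohol
Product: 38 C9 acetate
Conditions: Ac2O, DMAP, Et3N, CH2Cl2, rt → 40 °C
Reagents that add atoms: acetic anhydride, CC(=O)OC(C)=O
Why: DMAP-catalysed acetylation installs the final C9 ester and prevents O9 from forming a lactol with the C2 aldehyde later.

Step 25
Reactants: 38 tris-TBS ether
Product: 39 C2,C3-diol (both primary; C14–OTBS kept)
Conditions: HF·pyridine, pyridine, THF, 0 °C
Reagents that add atoms: none
Why: Selective desilylation; primary TBS ethers are cleaved by buffered HF·pyridine well before the secondary neopentyl C14 ether.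

Step 26
Reactants: 39 diol
Product: 40 C2,C3-dialdehyde
Conditions: Dess–Martin periodinane, NaHCO3, CH2Cl2, 0 °C → rt
Reagents that add atoms: none
Why: Dess–Martin oxidation of both primary alcohols under buffered conditions that do not enolise the C3 aldehyde toward C4.

Step 27
Reactants: 40 dialdehyde
Product: 41 tricyclic (2R,3S)-2,3-diol (eight-membered ring closed)
Conditions: SmI2 (4 equiv), THF, 0.002 M, slow addition of 40, rt
Reagents that add atoms: none
Why: Intramolecular pinacol coupling, a known way to close the eight-membered ring of bicyclo[5.3.1]undecane frameworks: a samarium-bridged, nearly eclipsed O–C2–C3–O array is compatible with a C1–C2–C3–C4 torsion near 100° (a normal cyclooctane value), which corresponds to the threo diol, whereas the erythro diol would need quaternary C1 and C4 eclipsed, and of the two threo arrays the trans ring-A fusion and the cis anchoring at C4/C8 should allow only the one with both metal alkoxides on the outer rim.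

Step 28
Reactants: 41 diol silyl ether
Product: 42 2,3,14-triol
Conditions: HF·pyridine, MeCN, rt → 40 °C
Reagents that add atoms: none
Why: Acidic fluoride desilylation of the hindered C14 ether; no acyl migration is expected in this medium.

Step 29
Reactants: 42 triol
Product: 43 2,3,9,14-tetraacetate with C5=C6 and C11=C20
Conditions: Ac2O, DMAP, pyridine, 40 °C
Reagents that add atoms: acetic anhydride, CC(=O)OC(C)=O
Why: Exhaustive DMAP-catalysed acetylation of the three secondary hydroxyls before the tertiary C11 hydroxyl exists.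

Step 30
Reactants: 43 diene tetraacetate
Product: 44 11,20-epoxide (oxygen on the face opposite C15)
Conditions: mCPBA, NaHCO3, CH2Cl2, 0 °C
Reagents that add atoms: 3-chloroperbenzoic acid, O=C(OO)c1cccc(Cl)c1
Why: Prilezhaev epoxidation: the unactivated 1,1-disubstituted alkene reacts before C5=C6, which is deactivated by two allylic C–O bonds and screened on both faces, and the peracid approaches anti to the axial C15 methyl (1,3-related to C11), so oxygen ends equatorial and C20 axial.

Step 31
Reactants: 44 epoxide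
Product: 45 chlorohydrin (C11–OH, C20–Cl)
Conditions: LiCl, AcOH, THF, rt
Reagents that add atoms: lithium chloride, [Li+].[Cl-]
Why: Regioselective SN2 opening of a 1,1-disubstituted epoxide at its CH2 terminus by chloride under weakly acidic conditions; the C11–O bond and hence the configuration are retained.

Step 32
Reactants: 45 chlorohydrin
Product: 46 fragilide F
Conditions: Ca(OCl)2, solid CO2, CH2Cl2–H2O, 0 °C
Reagents that add atoms: calcium hypochlorite, [Ca+2].[O-]Cl.[O-]Cl
Why: Ene-type allylic chlorination of a trisubstituted alkene with HOCl: chlorine bonds to the less substituted C6 on the pyran face not covered by the C3–C2–C1–C10–C9 bridge (cis to O7), and the proton is lost from C16 because loss of the bridgehead C4–H would give a strained bridgehead enol ether.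

**Compound list**
1 | methyl 3-methylfuran-2-carboxylate | Cc1ccoc1C(=O)OC | starting material
2 | (3-methylfuran-2-yl)methanol | Cc1ccoc1CO | intermediate
3 | tert-butyldimethyl[(3-methylfuran-2-yl)methoxy]silane | Cc1ccoc1CO[Si](C)(C)C(C)(C)C | intermediate
4 | methyl glycolate | OCC(=O)OC | starting material
5 | methyl 2-(triethylsilyloxy)acetate | CC[Si](CC)(CC)OCC(=O)OC | intermediate
6 | N-methoxy-N-methyl-2-(triethylsilyloxy)acetamide | CC[Si](CC)(CC)OCC(=O)N(C)OC | intermediate
7 | 5-lithio derivative of 3 | Cc1cc([Li])oc1CO[Si](C)(C)C(C)(C)C | intermediate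
8 | 1-[5-(tert-butyldimethylsilyloxymethyl)-4-methylfuran-2-yl]-2-(triethylsilyloxy)ethan-1-one | Cc1cc(C(=O)CO[Si](CC)(CC)CC)oc1CO[Si](C)(C)C(C)(C)C | intermediate
9 | (E)-but-2-ene | C/C=C/C | starting material
10 | (E)-crotylpotassium | C/C=C/C[K] | intermediate
11 | diisopropyl (E)-but-2-en-1-ylboronate | C/C=C/CB(OC(C)C)OC(C)C | intermediate
12 | (2R,3S)-2-[5-(tert-butyldimethylsilyloxymethyl)-4-methylfuran-2-yl]-3-methyl-1-(triethylsilyloxy)pent-4-en-2-ol (key-step precursor) | Cc1cc([C@@](O)([C@@H](C)C=C)CO[Si](CC)(CC)CC)oc1CO[Si](C)(C)C(C)(C)C | intermediate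
13 | 2,3,7-trioxabicyclo[2.2.1]hept-5-ene from O2 addition across C4/C7 of 12 (both facial isomers; C8, C17 as in 12) | CC1=CC2(OOC1(CO[Si](C)(C)C(C)(C)C)O2)[C@@](O)([C@@H](C)C=C)CO[Si](CC)(CC)CC | intermediate
14 | (Z)-enedione, C4 and C7 ketones cis on C5(CH3)=C6H, free C8 carbinol | O=C(CO[Si](C)(C)C(C)(C)C)/C(C)=C\C(=O)[C@@](O)([C@@H](C)C=C)CO[Si](CC)(CC)CC | intermediate
15 | 6-hydroxy-2H-pyran-3(6H)-one: C4(OH)(CH2OTBS) with OH on the face of C9, C5-methyl enone, C7 ketone, C8 bearing CH2OTES and (S)-but-3-en-2-yl (key-step product) | CC=1[C@@](O)(CO[Si](C)(C)C(C)(C)C)O[C@]([C@@H](C)C=C)(CO[Si](CC)(CC)CC)C(=O)C=1 | intermediate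
16 | C9-hydroxy analogue of 15 | CC=1[C@@](O)(CO[Si](C)(C)C(C)(C)C)O[C@]([C@@H](C)C=C)(CO)C(=O)C=1 | intermediate
17 | 6,8-dioxabicyclo[3.2.1]oct-3-en-2-one, O9 bridging C9 to C4, CH2OTBS on C4, (S)-but-3-en-2-yl on C8 | CC=1[C@]2(CO[Si](C)(C)C(C)(C)C)OC[C@](O2)([C@@H](C)C=C)C(=O)C=1 | intermediate
18 | 2H-pyran-3(6H)-one with C4–H, CH2OTBS (C4) cis to CH2OH (C8), (S)-but-3-en-2-yl on C8 | CC=1[C@H](CO[Si](C)(C)C(C)(C)C)O[C@]([C@@H](C)C=C)(CO)C(=O)C=1 | intermediate
19 | C9 triethylsilyl ether of 18 | CC=1[C@H](CO[Si](C)(C)C(C)(C)C)O[C@]([C@@H](C)C=C)(CO[Si](CC)(CC)CC)C(=O)C=1 | intermediate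
20 | 1,2,4-trioxolane of the vinyl group of 19 | CC=1[C@H](CO[Si](C)(C)C(C)(C)C)O[C@]([C@@H](C)C2OCOO2)(CO[Si](CC)(CC)CC)C(=O)C=1 | intermediate
21 | C19 aldehyde, C7 enone | CC=1[C@H](CO[Si](C)(C)C(C)(C)C)O[C@]([C@@H](C)C=O)(CO[Si](CC)(CC)CC)C(=O)C=1 | intermediate
22 | C7,C19-diol, O7 cis to C17 | CC=1[C@H](CO[Si](C)(C)C(C)(C)C)O[C@]([C@@H](C)CO)(CO[Si](CC)(CC)CC)[C@@H](O)C=1 | intermediate
23 | C19 lactol (both anomers) | CC=1[C@H](CO[Si](C)(C)C(C)(C)C)O[C@]2([C@@H](C)C(O)O[C@H]2C=1)CO[Si](CC)(CC)CC | intermediate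
24 | cis-fused pyran γ-lactone, C4, C7, C8, C17 as in 46, CH2OTBS on C4, CH2OTES on C8 | CC=1[C@H](CO[Si](C)(C)C(C)(C)C)O[C@]2([C@@H](C)C(=O)O[C@H]2C=1)CO[Si](CC)(CC)CC | intermediate
25 | C9 aldehyde of the pyran lactone | CC=1[C@H](CO[Si](C)(C)C(C)(C)C)O[C@]2([C@@H](C)C(=O)O[C@H]2C=1)C=O | intermediate
26 | methacrolein | CC(=C)C=O | starting material
27 | (E)-1-(trimethylsilyloxy)buta-1,3-diene | C=C/C=C/O[Si](C)(C)C | starting material
28 | (1R,2S)-1-methyl-2-(trimethylsilyloxy)cyclohex-3-ene-1-carbaldehyde | C1=C[C@H](O[Si](C)(C)C)[C@](C)(C=O)CC1 | intermediate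
29 | primary alcohol from 28, TMS ether intact | C1=C[C@H](O[Si](C)(C)C)[C@](C)(CO)CC1 | intermediate
30 | (1S,6S)-6-(hydroxymethyl)-6-methylcyclohex-2-en-1-ol | C1=C[C@H](O)[C@](C)(CO)CC1 | intermediate
31 | bis-TBS ether of 30 | C1=C[C@H](O[Si](C)(C)C(C)(C)C)[C@](C)(CO[Si](C)(C)C(C)(C)C)CC1 | intermediate
32 | (4S,5S)-4-(tert-butyldimethylsilyloxy)-5-(tert-butyldimethylsilyloxymethyl)-5-methylcyclohex-2-en-1-one | O=C1C=C[C@H](O[Si](C)(C)C(C)(C)C)[C@](C)(CO[Si](C)(C)C(C)(C)C)C1 | intermediate
33 | cross-conjugated lithium dienolate of 32 | [Li]OC=1C=C[C@H](O[Si](C)(C)C(C)(C)C)[C@](C)(CO[Si](C)(C)C(C)(C)C)C=1 | intermediate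
34 | trimethylsilyl dienol ether of 32 (C10=C11(OTMS)–C12=C13) | C[Si](C)(C)OC=1C=C[C@H](O[Si](C)(C)C(C)(C)C)[C@](C)(CO[Si](C)(C)C(C)(C)C)C=1 | intermediate
35 | C9–C10 aldol, 9-OH, C11 enone, C1, C4, C7–C10, C14, C17 as in 46 | CC=1[C@H](CO[Si](C)(C)C(C)(C)C)O[C@]2([C@@H](C)C(=O)O[C@H]2C=1)[C@@H](O)[C@H]1C(=O)C=C[C@H](O[Si](C)(C)C(C)(C)C)[C@]1(C)CO[Si](C)(C)C(C)(C)C | intermediate
36 | 12,13-dihydro derivative of 35 (C11 ketone) | CC=1[C@H](CO[Si](C)(C)C(C)(C)C)O[C@]2([C@@H](C)C(=O)O[C@H]2C=1)[C@@H](O)[C@H]1C(=O)CC[C@H](O[Si](C)(C)C(C)(C)C)[C@]1(C)CO[Si](C)(C)C(C)(C)C | intermediate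
37 | C11=C20 methylene compound, 9-OH | CC=1[C@H](CO[Si](C)(C)C(C)(C)C)O[C@]2([C@@H](C)C(=O)O[C@H]2C=1)[C@@H](O)[C@H]1C(=C)CC[C@H](O[Si](C)(C)C(C)(C)C)[C@]1(C)CO[Si](C)(C)C(C)(C)C | intermediate
38 | 9-acetate of 37 | CC=1[C@H](CO[Si](C)(C)C(C)(C)C)O[C@]2([C@@H](C)C(=O)O[C@H]2C=1)[C@@H](OC(C)=O)[C@H]1C(=C)CC[C@H](O[Si](C)(C)C(C)(C)C)[C@]1(C)CO[Si](C)(C)C(C)(C)C | intermediate
39 | C2,C3 primary diol, 9-OAc, 14-OTBS | CC=1[C@H](CO)O[C@]2([C@@H](C)C(=O)O[C@H]2C=1)[C@@H](OC(C)=O)[C@H]1C(=C)CC[C@H](O[Si](C)(C)C(C)(C)C)[C@]1(C)CO | intermediate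
40 | C2,C3 dialdehyde | CC=1[C@H](C=O)O[C@]2([C@@H](C)C(=O)O[C@H]2C=1)[C@@H](OC(C)=O)[C@H]1C(=C)CC[C@H](O[Si](C)(C)C(C)(C)C)[C@]1(C)C=O | intermediate
41 | tricyclic (2R,3S)-diol, 9-OAc, 14-OTBS, C5=C6, C11=C20 | CC=1[C@H]2O[C@]3([C@@H](C)C(=O)O[C@H]3C=1)[C@@H](OC(C)=O)[C@H]1C(=C)CC[C@H](O[Si](C)(C)C(C)(C)C)[C@]1(C)[C@@H](O)[C@@H]2O | intermediate
42 | 2,3,14-triol 9-acetate | CC=1[C@H]2O[C@]3([C@@H](C)C(=O)O[C@H]3C=1)[C@@H](OC(C)=O)[C@H]1C(=C)CC[C@H](O)[C@]1(C)[C@@H](O)[C@@H]2O | intermediate
43 | 2,3,9,14-tetraacetate, C5=C6, C11=C20 | CC=1[C@H]2O[C@]3([C@@H](C)C(=O)O[C@H]3C=1)[C@@H](OC(C)=O)[C@H]1C(=C)CC[C@H](OC(C)=O)[C@]1(C)[C@@H](OC(C)=O)[C@@H]2OC(C)=O | intermediate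
44 | 11,20-epoxide of 43 (O anti to C15) | CC=1[C@H]2O[C@]3([C@@H](C)C(=O)O[C@H]3C=1)[C@@H](OC(C)=O)[C@H]1[C@@]4(CO4)CC[C@H](OC(C)=O)[C@]1(C)[C@@H](OC(C)=O)[C@@H]2OC(C)=O | intermediate
45 | (11R)-chlorohydrin, C5=C6 still in place | CC=1[C@H]2O[C@]3([C@@H](C)C(=O)O[C@H]3C=1)[C@@H](OC(C)=O)[C@H]1[C@@](O)(CCl)CC[C@H](OC(C)=O)[C@]1(C)[C@@H](OC(C)=O)[C@@H]2OC(C)=O | intermediate
46 | fragilide F (1R,2R,3R,4R,6S,7R,8R,9S,10S,11R,14S,17R) | C=C1[C@H]2O[C@]3([C@@H](C)C(=O)O[C@H]3[C@H]1Cl)[C@@H](OC(C)=O)[C@H]1[C@@](O)(CCl)CC[C@H](OC(C)=O)[C@]1(C)[C@@H](OC(C)=O)[C@@H]2OC(C)=O | target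

**Count.** Total steps: 32. Longest linear sequence: 24 (steps 1, 2, 5, 7–15, 21–32).

**Steps most likely to fail**

Step 27. Closure of the strained, bridged eight-membered ring may be slow. Plain reduction of the aldehydes, reductive scission of the C4–O bond next to the C3 ketyl, or erythro-selective coupling could then take over.
- The fallback replaces reductive C–C coupling by ring-closing metathesis followed by stepwise oxygenation. It sets out from 38 and returns at 44.
- The exocyclic alkene of 38 is first masked with mCPBA as the spiro-epoxide F1.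
- TBAF/AcOH at 0 °C frees the two primary hydroxyls to give the epoxy diol F2, and Dess–Martin oxidation gives the epoxy dialdehyde F3.
- Double Wittig methylenation (Ph3P=CH2) gives the divinyl compound F4.
- The second-generation Grubbs catalyst (H2IMes)(PCy3)Cl2Ru=CHPh in hot dilute toluene closes the Z-cyclooctene F5.
- OsO4/NMO should add to the exposed outer face of the strained alkene and give the cis-diol F6, in which C3 is correct and C2 is epimeric.
- One equivalent of Ac2O acetylates the less hindered C3 hydroxyl to give the monoacetate F7, and Dess–Martin oxidation gives the C2 ketone F8.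
- NaBH4, which should also arrive from the outer face, gives the 2R alcohol F9.
- TBAF/AcOH then frees O14 to give the 2,14-diol F10, and acetylation gives 44.

Step 21. The two neopentyl-type partners may combine too slowly, so that protodesilylation of the dienol ether wins, or the simple diastereoselection at C9 may erode.
- The fallback moves the control of C9 from the C–C bond formation to a ketone reduction. It sets out from 32 (with 25) and returns at 37.
- The lithium dienolate 33, made from 32 with LDA, is added directly to 25. The closed chair transition state of a cyclic enolate should give the 9,10-anti aldol F11.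
- Copper hydride reduction gives the saturated ketone F12, and Lombardo methylenation gives the 9-epi alcohol F13.
- Dess–Martin oxidation gives the C9 ketone F14.
- Immediate reduction with Zn(BH4)2, chelated between the C9 carbonyl and the pyran oxygen O8, should deliver hydride from the face that gives 37.

Step 32. Facial selectivity may be poor, with chlorine delivered to the upper face if the carbon bridge leans away from C5=C6. Allylic scrambling of the chloride is a second risk.
- The fallback turns an upper-face attack to advantage. It sets out from 45 and returns at 46.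
- A Schenck ene reaction (O2, tetraphenylporphyrin, light) on that same face gives the allylic hydroperoxide F15.
- PPh3 reduces it to the 6-epi allylic alcohol F16.
- An Appel reaction (PPh3, CCl4) replaces the hydroxyl by chloride with inversion to give 46.

**Further compounds**
F1 | step 27 | 11,20-epoxide of 38 | CC=1[C@H](CO[Si](C)(C)C(C)(C)C)O[C@]2([C@@H](C)C(=O)O[C@H]2C=1)[C@@H](OC(C)=O)[C@H]1[C@@]3(CO3)CC[C@H](O[Si](C)(C)C(C)(C)C)[C@]1(C)CO[Si](C)(C)C(C)(C)C
F2 | step 27 | epoxy C2,C3-diol | CC=1[C@H](CO)O[C@]2([C@@H](C)C(=O)O[C@H]2C=1)[C@@H](OC(C)=O)[C@H]1[C@@]3(CO3)CC[C@H](O[Si](C)(C)C(C)(C)C)[C@]1(C)CO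
F3 | step 27 | epoxy C2,C3-dialdehyde | CC=1[C@H](C=O)O[C@]2([C@@H](C)C(=O)O[C@H]2C=1)[C@@H](OC(C)=O)[C@H]1[C@@]3(CO3)CC[C@H](O[Si](C)(C)C(C)(C)C)[C@]1(C)C=O
F4 | step 27 | C1,C4-divinyl compound | CC=1[C@H](C=C)O[C@]2([C@@H](C)C(=O)O[C@H]2C=1)[C@@H](OC(C)=O)[C@H]1[C@@]3(CO3)CC[C@H](O[Si](C)(C)C(C)(C)C)[C@]1(C)C=C
F5 | step 27 | tricyclic (2Z)-cyclooctene | CC=1[C@H]2O[C@]3([C@@H](C)C(=O)O[C@H]3C=1)[C@@H](OC(C)=O)[C@H]1[C@@]4(CO4)CC[C@H](O[Si](C)(C)C(C)(C)C)[C@]1(C)/C=C\2
F6 | step 27 | cis-2,3-diol (2-epi) | CC=1[C@H]2O[C@]3([C@@H](C)C(=O)O[C@H]3C=1)[C@@H](OC(C)=O)[C@H]1[C@@]4(CO4)CC[C@H](O[Si](C)(C)C(C)(C)C)[C@]1(C)[C@H](O)[C@@H]2O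
F7 | step 27 | 3-monoacetate of F6 | CC=1[C@H]2O[C@]3([C@@H](C)C(=O)O[C@H]3C=1)[C@@H](OC(C)=O)[C@H]1[C@@]4(CO4)CC[C@H](O[Si](C)(C)C(C)(C)C)[C@]1(C)[C@H](O)[C@@H]2OC(C)=O
F8 | step 27 | C2 ketone | CC=1[C@H]2O[C@]3([C@@H](C)C(=O)O[C@H]3C=1)[C@@H](OC(C)=O)[C@H]1[C@@]4(CO4)CC[C@H](O[Si](C)(C)C(C)(C)C)[C@]1(C)C(=O)[C@@H]2OC(C)=O
F9 | step 27 | (2R)-alcohol 3,9-diacetate | CC=1[C@H]2O[C@]3([C@@H](C)C(=O)O[C@H]3C=1)[C@@H](OC(C)=O)[C@H]1[C@@]4(CO4)CC[C@H](O[Si](C)(C)C(C)(C)C)[C@]1(C)[C@@H](O)[C@@H]2OC(C)=O
F10 | step 27 | 2,14-diol 3,9-diacetate | CC=1[C@H]2O[C@]3([C@@H](C)C(=O)O[C@H]3C=1)[C@@H](OC(C)=O)[C@H]1[C@@]4(CO4)CC[C@H](O)[C@]1(C)[C@@H](O)[C@@H]2OC(C)=O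
F11 | step 21 | 9-epi aldol (9,10-anti) | CC=1[C@H](CO[Si](C)(C)C(C)(C)C)O[C@]2([C@@H](C)C(=O)O[C@H]2C=1)[C@H](O)[C@H]1C(=O)C=C[C@H](O[Si](C)(C)C(C)(C)C)[C@]1(C)CO[Si](C)(C)C(C)(C)C
F12 | step 21 | 9-epi saturated ketone | CC=1[C@H](CO[Si](C)(C)C(C)(C)C)O[C@]2([C@@H](C)C(=O)O[C@H]2C=1)[C@H](O)[C@H]1C(=O)CC[C@H](O[Si](C)(C)C(C)(C)C)[C@]1(C)CO[Si](C)(C)C(C)(C)C
F13 | step 21 | 9-epi methylene alcohol | CC=1[C@H](CO[Si](C)(C)C(C)(C)C)O[C@]2([C@@H](C)C(=O)O[C@H]2C=1)[C@H](O)[C@H]1C(=C)CC[C@H](O[Si](C)(C)C(C)(C)C)[C@]1(C)CO[Si](C)(C)C(C)(C)C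
F14 | step 21 | C9 ketone | CC=1[C@H](CO[Si](C)(C)C(C)(C)C)O[C@]2([C@@H](C)C(=O)O[C@H]2C=1)C(=O)[C@H]1C(=C)CC[C@H](O[Si](C)(C)C(C)(C)C)[C@]1(C)CO[Si](C)(C)C(C)(C)C
F15 | step 32 | C6 allylic hydroperoxide (upper face), C5=C16 | C=C1[C@H]2O[C@]3([C@@H](C)C(=O)O[C@H]3[C@@H]1OO)[C@@H](OC(C)=O)[C@H]1[C@@](O)(CCl)CC[C@H](OC(C)=O)[C@]1(C)[C@@H](OC(C)=O)[C@@H]2OC(C)=O
F16 | step 32 | C6 allylic alcohol (upper face), C5=C16 | C=C1[C@H]2O[C@]3([C@@H](C)C(=O)O[C@H]3[C@@H]1O)[C@@H](OC(C)=O)[C@H]1[C@@](O)(CCl)CC[C@H](OC(C)=O)[C@]1(C)[C@@H](OC(C)=O)[C@@H]2OC(C)=O
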